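The route rests on the disconnection of the middle dihydrobenzofuran (DHB 2) at C3–aryl; the outer ones (DHB 1 with the styryl group, DHB 3 with the 3,5-dihydroxyphenyl group) are two copies of one bromide, 12. C3 of DHB 2 is the benzylic carbon ortho to the ring oxygen O1 on its benzo ring, hence the exocyclic carbon of an ortho-quinone methide. In one flask the C4 aryllithium of DHB 3 adds to an ortho-OBoc salicylaldehyde carried by DHB 1 (aldehyde 15), the quinone methide forms, and a chiral 4-methoxybenzyl sulfonium ylide closes the furan ring by (4+1) annulation, setting C2 and C3.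

Key step: step 9

Assumption: both enantiomers of isothiocineole and the Grignard solution 9 are bought, and the enantiomer of the sulfonium salt that leads to the (2R,3R) ring is used as 6, the one that leads to the (2S,3S) ring as 8.

Step 1
Reactants: 1 2-bromo-4,6-dimethoxybenzaldehyde
Product: 2 2-bromo-6-hydroxy-4-methoxybenzaldehyde
Conditions: BCl3 (1.2 equiv), CH2Cl2, −78 to 0 °C; then H2O
Reagents that add atoms: none
Why: BCl3 chelates between the aldehyde oxygen and the ortho methoxy oxygen, so only that methyl ether is cleaved (chelation-directed regioselective ortho-demethylation), and the para methoxy group and the aryl bromide are untouched.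

Step 2
Reactants: 2 2-bromo-6-hydroxy-4-methoxybenzaldehyde
Product: 3 tert-butyl (3-bromo-2-formyl-5-methoxyphenyl) carbonate
Conditions: Boc2O, i-Pr2NEt, 4-(dimethylamino)pyridine (cat.), THF, 0 °C to rt
Reagents that add atoms: di-tert-butyl dicarbonate (Boc2O), CC(C)(C)OC(=O)OC(=O)OC(C)(C)C
Why: Nucleophile-catalysed O-acylation of the phenol gives the aryl tert-butyl carbonate that later acts as migrating and leaving group for quinone methide formation.

Step 3
Reactants: 4 4-methoxybenzyl bromide; 5 4,7,7-trimethyl-6-thiabicyclo[3.2.1]octane (isothiocineole, one enantiomer)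
Product: 6 6-(4-methoxybenzyl)-4,7,7-trimethyl-6-thiabicyclo[3.2.1]octan-6-ium tetrafluoroborate (benzyl group exo, on the side of the one-carbon bridge)
Conditions: NaBF4, CH2Cl2/H2O, rt
Reagents that add atoms: sodium tetrafluoroborate, [Na+].F[B-](F)(F)F
Why: SN2 S-alkylation of the thioether by the benzylic bromide, with exchange of bromide for non-nucleophilic BF4− to prevent reversal, should give one sulfonium diastereomer because only the exo lone pair is accessible.

Step 4
Reactants: 4 4-methoxybenzyl bromide; 7 4,7,7-trimethyl-6-thiabicyclo[3.2.1]octane (isothiocineole, enantiomer of 5)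
Product: 8 6-(4-methoxybenzyl)-4,7,7-trimethyl-6-thiabicyclo[3.2.1]octan-6-ium tetrafluoroborate (enantiomer of 6)
Conditions: NaBF4, CH2Cl2/H2O, rt
Reagents that add atoms: sodium tetrafluoroborate, [Na+].F[B-](F)(F)F
Why: The same S-alkylation with the mirror-image sulfide gives the enantiomeric salt.

Step 5
Reactants: 9 3,5-dimethoxyphenylmagnesium chloride; 3 tert-butyl (3-bromo-2-formyl-5-methoxyphenyl) carbonate; 6 sulfonium tetrafluoroborate from isothiocineole (enantiomer giving the (2R,3R) ring)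
Product: 12 (2R,3R)-4-bromo-3-(3,5-dimethoxyphenyl)-6-methoxy-2-(4-methoxyphenyl)-2,3-dihydro-1-benzofuran (trans), via sulfonium ylide 10 (not isolated), via ortho-quinone methide 11 (not isolated)
Conditions: 9 (1.0 equiv), THF, −78 °C; then ylide 10 (from 6, LiN(SiMe3)2, THF, −78 °C); −78 °C to rt; H2O
Reagents that add atoms: none
Why: Grignard addition to the aldehyde is followed on warming by Boc migration to the benzylic alkoxide and loss of tert-butyl carbonate to give quinone methide 11, which ylide 10 traps by conjugate addition and 5-exo-tet displacement of the sulfide ((4+1) sulfur-ylide annulation), the sulfide fixing the face of the ylide carbon and the anti arrangement of the two aryl groups in the C–C bond-forming event relaying this to C3, so that the trans-(2R,3R) ring should form.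

Step 6
Reactants: 12 (2R,3R)-4-bromo-3-(3,5-dimethoxyphenyl)-6-methoxy-2-(4-methoxyphenyl)-2,3-dihydro-1-benzofuran
Product: 13 2-[(2R,3R)-4-bromo-6-methoxy-2-(4-methoxyphenyl)-2,3-dihydro-1-benzofuran-3-yl]-4,6-dimethoxybenzaldehyde
Conditions: POCl3 (1.2 equiv), DMF, 0 to 50 °C; then aq NaOAc, rt
Reagents that add atoms: N,N-dimethylformamide, CN(C)C=O; water, O
Why: In this Vilsmeier–Haack formylation the chloroiminium ion should attack the most electron-rich ring, the 3,5-dimethoxyphenyl group, at C2 (equivalent to C6 by rotation), which is para to one methoxy group and ortho to the other like the reactive 4-position of a 1,3-dimethoxyarene, whereas the position between the two methoxy groups corresponds to the unreactive 2-position, ring A is deactivated by bromine and the anisyl ring has only one donor; no stereocentre is touched.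

Step 7
Reactants: 13 2-[(2R,3R)-4-bromo-6-methoxy-2-(4-methoxyphenyl)-2,3-dihydro-1-benzofuran-3-yl]-4,6-dimethoxybenzaldehyde
Product: 14 2-[(2R,3R)-4-bromo-6-methoxy-2-(4-methoxyphenyl)-2,3-dihydro-1-benzofuran-3-yl]-6-hydroxy-4-methoxybenzaldehyde
Conditions: BCl3 (1.2 equiv), CH2Cl2, −78 to 0 °C; then H2O
Reagents that add atoms: none
Why: As in step 1, BCl3 chelated between the aldehyde oxygen and the single ortho methoxy oxygen cleaves only that methyl ether (chelation-directed ortho-demethylation), and at low temperature with about one equivalent the other four methyl ethers and the trans dihydrobenzofuran should stay intact.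

Step 8
Reactants: 14 2-[(2R,3R)-4-bromo-6-methoxy-2-(4-methoxyphenyl)-2,3-dihydro-1-benzofuran-3-yl]-6-hydroxy-4-methoxybenzaldehyde
Product: 15 tert-butyl {3-[(2R,3R)-4-bromo-6-methoxy-2-(4-methoxyphenyl)-2,3-dihydro-1-benzofuran-3-yl]-2-formyl-5-methoxyphenyl} carbonate
Conditions: Boc2O, i-Pr2NEt, 4-(dimethylamino)pyridine (cat.), THF, 0 °C to rt
Reagents that add atoms: di-tert-butyl dicarbonate (Boc2O), CC(C)(C)OC(=O)OC(=O)OC(C)(C)C
Why: O-acylation of the only free OH installs the carbonate needed for quinone methide generation, as in step 2.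

Step 9
Reactants: 12 (2R,3R)-4-bromo-3-(3,5-dimethoxyphenyl)-6-methoxy-2-(4-methoxyphenyl)-2,3-dihydro-1-benzofuran; 15 ortho-OBoc salicylaldehyde of DHB 1; 8 sulfonium tetrafluoroborate from isothiocineole (enantiomer giving the (2S,3S) ring)
Product: 19 (2R,3R)-4-bromo-3-{(2S,3S)-3-[(2R,3R)-3-(3,5-dimethoxyphenyl)-6-methoxy-2-(4-methoxyphenyl)-2,3-dihydro-1-benzofuran-4-yl]-6-methoxy-2-(4-methoxyphenyl)-2,3-dihydro-1-benzofuran-4-yl}-6-methoxy-2-(4-methoxyphenyl)-2,3-dihydro-1-benzofuran, via aryllithium 16 (not isolated), via sulfonium ylide 17 (not isolated), via ortho-quinone methide 18 (not isolated)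
Conditions: 12, t-BuLi (2.0 equiv), THF, −78 °C; 15, −78 °C; then ylide 17 (from 8, LiN(SiMe3)2, THF, −78 °C) and MgBr2·OEt2, −78 to 0 °C; H2O
Reagents that add atoms: none
Why: Aryllithium 16 adds to the aldehyde of 15 and so forms the bond between C4 of DHB 3 and the future C3 of DHB 2; the alkoxide takes over the Boc group, MgBr2 triggers loss of tert-butyl carbonate from the phenoxide to give quinone methide 18, and ylide 17 adds to its exocyclic carbon before the phenoxide displaces the sulfide. The closest known reaction types are the organometallic-triggered generation of ortho-quinone methides from ortho-OBoc salicylaldehydes and the (4+1) annulation of ortho-quinone methides with sulfonium ylides, here run in one flask. The furan ring of DHB 2 closes by 5-exo-tet displacement at the ylide carbon (O1 onto C2), and the trans ring is also the thermodynamic one. C3 is set in the C–C bond-forming event by the rigid bicyclic sulfide, which exposes one face of the ylide carbon and places the two aryl groups anti; C2 follows as trans, and the chosen enantiomer of the sulfide is expected to select the (2S,3S) pair. The step needs 1,2-addition of 16 to the aldehyde rather than attack on the carbonate or Br/Li exchange with the aryl bromide of 15, which the far higher electrophilicity of the formyl group at −78 °C secures. It also needs reagent control at C3 over the bias of the two flanking dihydrobenzofurans, which rests on the strong face preference of the ylide and on the quinone methide being released only once the ylide is present, since the lithium phenoxide carbonate is stable at −78 °C.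

Step 10
Reactants: 19 octamethyl ether bromide
Product: 20 (2R,3R)-4-bromo-3-{(2S,3S)-3-[(2R,3R)-3-(3,5-dihydroxyphenyl)-6-hydroxy-2-(4-hydroxyphenyl)-2,3-dihydro-1-benzofuran-4-yl]-6-hydroxy-2-(4-hydroxyphenyl)-2,3-dihydro-1-benzofuran-4-yl}-2-(4-hydroxyphenyl)-2,3-dihydro-1-benzofuran-6-ol
Conditions: BBr3 (excess), CH2Cl2, −78 to 0 °C; MeOH then H2O
Reagents that add atoms: none
Why: BBr3 cleaves each aryl methyl ether through its Lewis acid adduct and bromide attack at methyl; the stilbene is not yet present, so no acid-induced cyclisation onto an alkene can occur, and any reversible opening of a C2–O bond should re-close to the more stable trans ring.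

Step 11
Reactants: 20 octaphenol bromide; 21 4-acetoxystyrene
Product: 23 Miyabenol A, via stilbene acetate 22 (not isolated)
Conditions: Pd(OAc)2 (cat.), P(o-tol)3, Et3N, DMF, 100 °C, argon; then K2CO3 (cat.), MeOH, rt; AcOH
Reagents that add atoms: none
Why: The Heck reaction (oxidative addition to the aryl bromide, syn insertion with aryl transfer to the terminal alkene carbon, syn β-hydride elimination) should give the E-stilbene, and base-catalysed methanolysis then removes the acetate without touching any stereocentre.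

Compound list
1 | 2-bromo-4,6-dimethoxybenzaldehyde | O=Cc1c(Br)cc(OC)cc1OC | starting material
2 | 2-bromo-6-hydroxy-4-methoxybenzaldehyde | O=Cc1c(Br)cc(OC)cc1O | intermediate
3 | tert-butyl (3-bromo-2-formyl-5-methoxyphenyl) carbonate | O=Cc1c(Br)cc(OC)cc1OC(=O)OC(C)(C)C | intermediate
4 | 4-methoxybenzyl bromide | COc1ccc(CBr)cc1 | starting material
5 | 4,7,7-trimethyl-6-thiabicyclo[3.2.1]octane (isothiocineole, one enantiomer; stereocentres of 5–8, 10 and 17 left unspecified in the SMILES) | CC1CCC2CC1SC2(C)C | starting material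
6 | 6-(4-methoxybenzyl)-4,7,7-trimethyl-6-thiabicyclo[3.2.1]octan-6-ium tetrafluoroborate, benzyl exo | CC1CCC2CC1[S+](Cc3ccc(OC)cc3)C2(C)C.F[B-](F)(F)F | intermediate
7 | 4,7,7-trimethyl-6-thiabicyclo[3.2.1]octane (enantiomer of 5) | CC1CCC2CC1SC2(C)C | starting material
8 | 6-(4-methoxybenzyl)-4,7,7-trimethyl-6-thiabicyclo[3.2.1]octan-6-ium tetrafluoroborate, benzyl exo (enantiomer of 6) | CC1CCC2CC1[S+](Cc3ccc(OC)cc3)C2(C)C.F[B-](F)(F)F | intermediate
9 | 3,5-dimethoxyphenylmagnesium chloride | COc1cc(OC)cc([Mg]Cl)c1 | starting material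
10 | (4-methoxyphenyl)methylide of sulfonium 6 | CC1CCC2CC1[S+]([CH-]c3ccc(OC)cc3)C2(C)C | intermediate
11 | 3-bromo-2-[(3,5-dimethoxyphenyl)methylidene]-5-methoxycyclohexa-3,5-dien-1-one | O=C1C=C(OC)C=C(Br)C1=Cc2cc(OC)cc(OC)c2 | intermediate
12 | (2R,3R)-4-bromo-3-(3,5-dimethoxyphenyl)-6-methoxy-2-(4-methoxyphenyl)-2,3-dihydro-1-benzofuran | Brc1cc(OC)cc2c1[C@@H](c1cc(OC)cc(OC)c1)[C@H](c1ccc(OC)cc1)O2 | intermediate
13 | 2-[(2R,3R)-4-bromo-6-methoxy-2-(4-methoxyphenyl)-2,3-dihydro-1-benzofuran-3-yl]-4,6-dimethoxybenzaldehyde | Brc1cc(OC)cc2c1[C@@H](c1cc(OC)cc(OC)c1C=O)[C@H](c1ccc(OC)cc1)O2 | intermediate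
14 | 2-[(2R,3R)-4-bromo-6-methoxy-2-(4-methoxyphenyl)-2,3-dihydro-1-benzofuran-3-yl]-6-hydroxy-4-methoxybenzaldehyde | Brc1cc(OC)cc2c1[C@@H](c1cc(OC)cc(O)c1C=O)[C@H](c1ccc(OC)cc1)O2 | intermediate
15 | tert-butyl {3-[(2R,3R)-4-bromo-6-methoxy-2-(4-methoxyphenyl)-2,3-dihydro-1-benzofuran-3-yl]-2-formyl-5-methoxyphenyl} carbonate | Brc1cc(OC)cc2c1[C@@H](c1cc(OC)cc(OC(=O)OC(C)(C)C)c1C=O)[C@H](c1ccc(OC)cc1)O2 | intermediate
16 | [(2R,3R)-3-(3,5-dimethoxyphenyl)-6-methoxy-2-(4-methoxyphenyl)-2,3-dihydro-1-benzofuran-4-yl]lithium | [Li]c1cc(OC)cc2c1[C@@H](c1cc(OC)cc(OC)c1)[C@H](c1ccc(OC)cc1)O2 | intermediate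
17 | (4-methoxyphenyl)methylide of sulfonium 8 (enantiomer of 10) | CC1CCC2CC1[S+]([CH-]c3ccc(OC)cc3)C2(C)C | intermediate
18 | ortho-quinone methide of ring 2: 5-methoxycyclohexa-3,5-dien-1-one bearing at C3 the DHB 1 unit (through its C3) and at C2 the exocyclic =CH– group attached to C4 of DHB 3 | O=C1C=C(OC)C=C([C@@H]2c3c(Br)cc(OC)cc3O[C@H]2c2ccc(OC)cc2)C1=Cc1cc(OC)cc2c1[C@@H](c1cc(OC)cc(OC)c1)[C@H](c1ccc(OC)cc1)O2 | intermediate
19 | (2R,3R)-4-bromo-3-{(2S,3S)-3-[(2R,3R)-3-(3,5-dimethoxyphenyl)-6-methoxy-2-(4-methoxyphenyl)-2,3-dihydro-1-benzofuran-4-yl]-6-methoxy-2-(4-methoxyphenyl)-2,3-dihydro-1-benzofuran-4-yl}-6-methoxy-2-(4-methoxyphenyl)-2,3-dihydro-1-benzofuran | Brc1cc(OC)cc2c1[C@@H](c1cc(OC)cc3c1[C@H](c1cc(OC)cc4c1[C@@H](c1cc(OC)cc(OC)c1)[C@H](c1ccc(OC)cc1)O4)[C@@H](c1ccc(OC)cc1)O3)[C@H](c1ccc(OC)cc1)O2 | intermediate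
20 | octaphenol bromide (19 with all eight methyl ethers cleaved) | Brc1cc(O)cc2c1[C@@H](c1cc(O)cc3c1[C@H](c1cc(O)cc4c1[C@@H](c1cc(O)cc(O)c1)[C@H](c1ccc(O)cc1)O4)[C@@H](c1ccc(O)cc1)O3)[C@H](c1ccc(O)cc1)O2 | intermediate
21 | 4-acetoxystyrene | CC(=O)Oc1ccc(C=C)cc1 | starting material
22 | Miyabenol A 4-O-acetate on the stilbene phenol | CC(=O)Oc1ccc(/C=C/c2cc(O)cc3c2[C@@H](c2cc(O)cc4c2[C@H](c2cc(O)cc5c2[C@@H](c2cc(O)cc(O)c2)[C@H](c2ccc(O)cc2)O5)[C@@H](c2ccc(O)cc2)O4)[C@H](c2ccc(O)cc2)O3)cc1 | intermediate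
23 | Miyabenol A | Oc1ccc(/C=C/c2cc(O)cc3c2[C@@H](c2cc(O)cc4c2[C@H](c2cc(O)cc5c2[C@@H](c2cc(O)cc(O)c2)[C@H](c2ccc(O)cc2)O5)[C@@H](c2ccc(O)cc2)O4)[C@H](c2ccc(O)cc2)O3)cc1 | target

Total step count: 11. Longest linear sequence: 9 steps (steps 1, 2, 5, 6, 7, 8, 9, 10, 11).

Steps most likely to fail

Step 9. The hindered aryllithium may be consumed by proton transfer or by attack on the carbonate before it reaches the doubly ortho-substituted aldehyde. The ylide may also add to the quinone methide under the steric bias of the two flanking dihydrobenzofurans instead of under sulfide control, giving poor facial selectivity at C3. Fallback, setting out from 12 and 14 and returning at 19: the ring is closed by a catalyst-controlled carbene C–H insertion instead of an ylide annulation. Phenol 14 is alkylated with 4 (K2CO3, DMF) to the 4-methoxybenzyl ether aldehyde F1. Aryllithium 16 (from 12, t-BuLi, THF, −78 °C) is added to it to give the diarylmethanol F2, and MnO2 oxidises this to the diaryl ketone F3. Anhydrous hydrazine with AcOH in EtOH at 100 °C (sealed tube) gives the hydrazone F4. MnO2 then converts F4 into the diaryldiazomethane F5, and Rh2(S-PTAD)4 (or its enantiomer, chosen so that C3 becomes S) inserts the donor/donor carbene into the OCH2Ar group to give the 2,3-cis dihydrobenzofuran F6. CF3CO2H in CH2Cl2 equilibrates C2 of this ring through the 4-methoxybenzyl cation to the trans isomer 19, the two outer rings being trans already.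

Step 6. The wanted position lies next to the hindered diarylmethine carbon, so the chloroiminium ion may instead attack ring A at C5 or C7 or the position between the two methoxy groups of the 3-aryl ring, giving poor site selectivity. Fallback, setting out from 2 (with 3 and 6) and returning at 14: the formyl group is carried in masked form through a second annulation instead of being introduced by electrophilic substitution. Phenol 2 is protected with MOMCl and i-Pr2NEt in CH2Cl2 as the methoxymethyl ether F7, and (Me3SiOCH2)2 with Me3SiOTf (cat.) in CH2Cl2 at −78 °C converts its aldehyde into the dioxolane F8. Br/Li exchange (t-BuLi, THF, −78 °C) gives the aryllithium F9, which adds to aldehyde 3. Ylide 10 (from 6 and LiN(SiMe3)2) and MgBr2·OEt2 then release the ortho-quinone methide F10 and close the trans-(2R,3R) ring of the acetal-protected dihydrobenzofuran F11, as in step 5. 2 M HCl in THF at 40 °C cleaves the dioxolane and the methoxymethyl ether of F11 to give 14.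

Step 11. The phenoxides may deactivate the palladium catalyst, the polyphenol may degrade oxidatively at 100 °C, and acetyl transfer or branched insertion of the styrene may erode the yield. Fallback, setting out from 20 and returning at 23: the phenols are masked before the coupling. TBSCl and imidazole in DMF give the octakis(silyl) ether F12. A Heck reaction with commercial 4-(tert-butyldimethylsilyloxy)styrene (Pd(OAc)2, P(o-tol)3, Et3N, DMF, 100 °C) gives the nonakis(silyl) ether F13, and Bu4NF buffered with AcOH in THF releases 23.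

Further compounds
F1 | step 9 | 2-[(2R,3R)-4-bromo-6-methoxy-2-(4-methoxyphenyl)-2,3-dihydro-1-benzofuran-3-yl]-4-methoxy-6-[(4-methoxybenzyl)oxy]benzaldehyde | Brc1cc(OC)cc2c1[C@@H](c1cc(OC)cc(OCc3ccc(OC)cc3)c1C=O)[C@H](c1ccc(OC)cc1)O2
F2 | step 9 | diarylmethanol from 16 and F1 (carbinol epimers) | Brc1cc(OC)cc2c1[C@@H](c1cc(OC)cc(OCc3ccc(OC)cc3)c1C(O)c1cc(OC)cc3c1[C@@H](c1cc(OC)cc(OC)c1)[C@H](c1ccc(OC)cc1)O3)[C@H](c1ccc(OC)cc1)O2
F3 | step 9 | diaryl ketone from F2 | Brc1cc(OC)cc2c1[C@@H](c1cc(OC)cc(OCc3ccc(OC)cc3)c1C(=O)c1cc(OC)cc3c1[C@@H](c1cc(OC)cc(OC)c1)[C@H](c1ccc(OC)cc1)O3)[C@H](c1ccc(OC)cc1)O2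
F4 | step 9 | hydrazone of F3 | Brc1cc(OC)cc2c1[C@@H](c1cc(OC)cc(OCc3ccc(OC)cc3)c1C(=NN)c1cc(OC)cc3c1[C@@H](c1cc(OC)cc(OC)c1)[C@H](c1ccc(OC)cc1)O3)[C@H](c1ccc(OC)cc1)O2
F5 | step 9 | diaryldiazomethane from F4 | Brc1cc(OC)cc2c1[C@@H](c1cc(OC)cc(OCc3ccc(OC)cc3)c1C(=[N+]=[N-])c1cc(OC)cc3c1[C@@H](c1cc(OC)cc(OC)c1)[C@H](c1ccc(OC)cc1)O3)[C@H](c1ccc(OC)cc1)O2
F6 | step 9 | C2 epimer of 19 in DHB 2 (2R,3S, cis) | Brc1cc(OC)cc2c1[C@@H](c1cc(OC)cc3c1[C@H](c1cc(OC)cc4c1[C@@H](c1cc(OC)cc(OC)c1)[C@H](c1ccc(OC)cc1)O4)[C@H](c1ccc(OC)cc1)O3)[C@H](c1ccc(OC)cc1)O2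
F7 | step 6 | 2-bromo-4-methoxy-6-(methoxymethoxy)benzaldehyde | O=Cc1c(Br)cc(OC)cc1OCOC
F8 | step 6 | 2-[2-bromo-4-methoxy-6-(methoxymethoxy)phenyl]-1,3-dioxolane | COCOc1cc(OC)cc(Br)c1C1OCCO1
F9 | step 6 | [2-(1,3-dioxolan-2-yl)-5-methoxy-3-(methoxymethoxy)phenyl]lithium | COCOc1cc(OC)cc([Li])c1C1OCCO1
F10 | step 6 | 3-bromo-2-{[2-(1,3-dioxolan-2-yl)-5-methoxy-3-(methoxymethoxy)phenyl]methylidene}-5-methoxycyclohexa-3,5-dien-1-one | O=C1C=C(OC)C=C(Br)C1=Cc2cc(OC)cc(OCOC)c2C3OCCO3
F11 | step 6 | (2R,3R)-4-bromo-3-[2-(1,3-dioxolan-2-yl)-5-methoxy-3-(methoxymethoxy)phenyl]-6-methoxy-2-(4-methoxyphenyl)-2,3-dihydro-1-benzofuran | Brc1cc(OC)cc2c1[C@@H](c1cc(OC)cc(OCOC)c1C1OCCO1)[C@H](c1ccc(OC)cc1)O2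
F12 | step 11 | octakis(tert-butyldimethylsilyl) ether of 20 | Brc1cc(O[Si](C)(C)C(C)(C)C)cc2c1[C@@H](c1cc(O[Si](C)(C)C(C)(C)C)cc3c1[C@H](c1cc(O[Si](C)(C)C(C)(C)C)cc4c1[C@@H](c1cc(O[Si](C)(C)C(C)(C)C)cc(O[Si](C)(C)C(C)(C)C)c1)[C@H](c1ccc(O[Si](C)(C)C(C)(C)C)cc1)O4)[C@@H](c1ccc(O[Si](C)(C)C(C)(C)C)cc1)O3)[C@H](c1ccc(O[Si](C)(C)C(C)(C)C)cc1)O2
F13 | step 11 | nonakis(tert-butyldimethylsilyl) ether of 23 | CC(C)(C)[Si](C)(C)Oc1ccc(/C=C/c2cc(O[Si](C)(C)C(C)(C)C)cc3c2[C@@H](c2cc(O[Si](C)(C)C(C)(C)C)cc4c2[C@H](c2cc(O[Si](C)(C)C(C)(C)C)cc5c2[C@@H](c2cc(O[Si](C)(C)C(C)(C)C)cc(O[Si](C)(C)C(C)(C)C)c2)[C@H](c2ccc(O[Si](C)(C)C(C)(C)C)cc2)O5)[C@@H](c2ccc(O[Si](C)(C)C(C)(C)C)cc2)O4)[C@H](c2ccc(O[Si](C)(C)C(C)(C)C)cc2)O3)cc1
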